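Take the mono adduct column apart first: the part bound in idle adduct is a gauge of the substrate left.

| flask | substrate | reagent | remark | time |
|---|---|---|---|---|
| blue | 0.020 M | 0.016 M (fed, over 20 min) | run made earlier; the fed solution adds 1.0 times the starting volume |  |
| violet | 0.020 M | 0.036 M (fed, over 20 min) | run made earlier; the fed solution adds 1.0 times the starting volume |  |
| amber | 0.040 M | 0.024 M (fed, over 20 min) | run made earlier; the fed solution adds 1.0 times the starting volume |  |
| flask | 0.020 M | 0.0240 M (fed, over 20 min) | the fed solution adds 1.0 times the starting volume | 50 min |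

| run | time / min | mono adduct / % | idle adduct / % |
|---|---|---|---|
| blue | 5.00 | 0 | 0.5 |
| blue | 10.0 | 1.9 | 2.5 |
| blue | 15.0 | 4.7 | 5.9 |
| blue | 30.0 | 8.0 | 11.4 |
| blue | 60.0 | 16.2 | 17.8 |
| violet | 5.00 | 1.6 | 1.0 |
| violet | 10.0 | 3.3 | 5.8 |
| violet | 15.0 | 7.8 | 9.7 |
| violet | 30.0 | 17.0 | 18.5 |
| violet | 60.0 | 26.9 | 20.9 |
| amber | 5.00 | 1.1 | 1.3 |
| amber | 10.0 | 3.0 | 3.7 |
| amber | 15.0 | 5.6 | 8.4 |
| amber | 30.0 | 11.3 | 17.2 |
| amber | 60.0 | 17.2 | 23.1 |

(readings scatter by 0.5 percentage points)

- a species is counted by the substrate in it: one idle adduct counts as two
- amounts and yields of mono adduct count idle adduct too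
- charges are per starting volume, the dose included; the dosed solution carries all of it
- reactions considered so far: substrate + mono adduct <-> idle adduct; reagent + other mono adduct -> bis adduct; reagent + mono adduct -> bis adduct; substrate + reagent -> other mono adduct; substrate + reagent -> mono adduct
- in an amount of mono adduct, one idle adduct counts as one mono adduct

1. how much mono adduct the flask holds at 50 min, in percent of the substrate charged
2. how much idle adduct the flask holds at 50 min, in percent of the substrate charged
3. how much substrate the flask holds at 50 min, in percent of the substrate charged
4. how much other mono adduct the flask holds at 50 min, in percent of the substrate charged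

Let m be a mono adduct reading and b the idle adduct reading over 2, the bound part of m. We take idle adduct to stand in equilibrium with substrate and mono adduct, so that g follows c_substrate:

g = b / (m − b)

Both steps from substrate and reagent have the same reactants, so we let other mono adduct grow as s·m. With bis adduct neglected, the fraction of substrate left is:

a = 1 − b − (1 + s)·m

After the feed, g/a should be equal at equal substrate charge. Blue at 60.0 min gives g = 1.22, and violet at 60.0 min gives 0.635. Setting the two ratios equal gives:

s = 1.28

This is a reading, with its scatter: the selectivity factor, other mono adduct made per mono adduct made.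

Is one number enough? Amber was not used, and with its substrate charge scaled in, s predicts g = 2.22 at 60.0 min, while amber reads 2.04.

The forecast gives mono adduct 18.5%, idle adduct 18%, substrate 63% and other mono adduct 4%, saying: “The other mono adduct is never observed”. On its mono and idle figures, our s gives a different split: other mono adduct 23.7% and substrate 48.8%.

The flask at 50 min gives mono adduct 18.4%, idle adduct 19.5%, substrate 46.4% and other mono adduct 25.1%.

    substrate + mono adduct ⇌ idle adduct, settled at all times (K = 241 M⁻¹)
    reagent + other mono adduct → bis adduct (k = 5.64 × 10⁻⁴ M⁻¹ s⁻¹)
    reagent + mono adduct → bis adduct (k = 0.00179 M⁻¹ s⁻¹)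
    substrate + reagent → other mono adduct (k = 0.0156 M⁻¹ s⁻¹)
    substrate + reagent → mono adduct (k = 0.0115 M⁻¹ s⁻¹)

In the flask at 50 min, substrate is used 1.4 times as fast toward other mono adduct as toward mono adduct, and s on the flask's mono adduct gives 23.6% other mono adduct against 25.1% found. The same flask left until 2.0 h holds 27.6% mono adduct, so s gives 35.3% other mono adduct, and it holds 37.9%.

(The runs stem from a simulated flask for an exercise, and the scatter is random.)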